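**Plan**
Numbering (used in all explanations): ring C1 (CMe2), C2 (CHBr), C3 (alkylidene carbon), C4 (CHCl), C5 (CH2), C6 (CHCl); side chain C7 (=CH), C8 (CH2Br). Chain C3 and C5 of the acyclic intermediates are C4 and C6 of the target.
Feature and cuts: Br–C2–C3(=C7)–C8–Br is a 1-vinylcyclohexene diene C2=C3–C7=C8 at the 1,4-dibromide level. C2–Br and C8–Br are cut back to a C2/C8 endoperoxide of that diene and C4–Cl to a C4 silyl ether. The diene is cut at C2=C3 and C7=C8 to the alkene and alkyne of one acyclic 1,7-enyne, and the chain at C5–C6 (aldol) and C6–C1 (prenyl formylation).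
Forward order: C1–C6 by γ-formylation of prenylmagnesium chloride, C5–C6 by aldol addition, the only carbocycle by ring-closing enyne metathesis, then a transient dioxine ring by [4+2] addition of singlet oxygen, C4–Cl, O–O cleavage and the two C–Br bonds.
Stereochemistry: C6 from a catalytic asymmetric aldol (inverted on chlorination); C4 from a hydroxyl-directed 1,3-anti reduction (inverted on chlorination); C2 from oxygen adding anti to the C4 silyl ether (inverted on bromination); the 3Z geometry from the cis-fused dioxine.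

Key step: step 7

Assumption: (S,S)-ProPhenol is taken to give the (5R)-aldol 6, the sense it shows with α-branched aldehydes and aryl methyl ketones; if the ynone shows the opposite sense, the (R,R)-ligand is used and nothing else changes.

**Step 1**
Reactants: 1 prenyl chloride; 2 N,N-dimethylformamide
Product: 4 2,2-dimethylbut-3-enal, via prenylmagnesium chloride 3 (not isolated)
Conditions: Mg, THF, 0 °C; then added to 2 (2 equiv), THF, −20 °C to rt; aq. HCl; distillation
Reagents that add atoms: none
Why: Bouveault-type formylation of an allylic Grignard reagent, in which 3 attacks the formamide through its γ-carbon in a six-membered transition state and the magnesium hemiaminal survives until acidic work-up, so the α-quaternary aldehyde (which can neither enolise nor isomerise) should be released without over-addition.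

**Step 2**
Reactants: 4 2,2-dimethylbut-3-enal; 5 4-(trimethylsilyl)but-3-yn-2-one
Product: 6 (5R)-5-hydroxy-6,6-dimethyl-1-(trimethylsilyl)oct-7-en-1-yn-3-one
Conditions: (S,S)-ProPhenol (10 mol %), Et2Zn (20 mol %), 4 Å molecular sieves, THF, 0 °C
Reagents that add atoms: none
Why: Direct catalytic asymmetric aldol addition of a methyl ynone under dinuclear zinc–ProPhenol catalysis, in which the zinc enolate of 5 adds to the non-enolisable α-quaternary aldehyde inside the chiral dinuclear pocket and so sets C6 as the (R)-carbinol.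

**Step 3**
Reactants: 6 (5R)-5-hydroxy-6,6-dimethyl-1-(trimethylsilyl)oct-7-en-1-yn-3-one
Product: 7 (3R,5R)-6,6-dimethyl-1-(trimethylsilyl)oct-7-en-1-yne-3,5-diol
Conditions: Me4NBH(OAc)3, MeCN–AcOH, −30 °C
Reagents that add atoms: none
Why: Evans–Saksena reduction, in which the C6 hydroxyl exchanges onto boron and delivers hydride to the ynone carbonyl through a chair transition state, which should give the 1,3-anti diol and so set C4 as the (R)-carbinol.

**Step 4**
Reactants: 7 (3R,5R)-6,6-dimethyl-1-(trimethylsilyl)oct-7-en-1-yne-3,5-diol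
Product: 8 (3R,5R)-3-[(tert-butyldimethylsilyl)oxy]-6,6-dimethyl-1-(trimethylsilyl)oct-7-en-1-yn-5-ol
Conditions: TBSCl (1.05 equiv), imidazole, CH2Cl2, −20 to 0 °C
Reagents that add atoms: tert-butyldimethylsilyl chloride, CC(C)(C)[Si](C)(C)Cl
Why: Sterically controlled monosilylation, since the propargylic C4 hydroxyl next to the slim alkyne should react far faster than the C6 hydroxyl flanked by the quaternary carbon.

**Step 5**
Reactants: 8 (3R,5R)-3-[(tert-butyldimethylsilyl)oxy]-6,6-dimethyl-1-(trimethylsilyl)oct-7-en-1-yn-5-ol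
Product: 9 tert-butyl{[(3R,5S)-5-chloro-6,6-dimethyl-1-(trimethylsilyl)oct-7-en-1-yn-3-yl]oxy}dimethylsilane
Conditions: PPh3, CCl4, 1,2-dichloroethane, 70 °C
Reagents that add atoms: tetrachloromethane, ClC(Cl)(Cl)Cl
Why: Appel chlorination, in which the alkoxyphosphonium chloride ion pair collapses by SN2 with inversion at C6, the neutral non-ionising medium being what spares this neopentyl-type centre a Wagner–Meerwein shift, as in the classical neopentyl cases.

**Step 6**
Reactants: 9 tert-butyl{[(3R,5S)-5-chloro-6,6-dimethyl-1-(trimethylsilyl)oct-7-en-1-yn-3-yl]oxy}dimethylsilane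
Product: 10 tert-butyl{[(3R,5S)-5-chloro-6,6-dimethyloct-7-en-1-yn-3-yl]oxy}dimethylsilane
Conditions: K2CO3 (cat.), MeOH, rt
Reagents that add atoms: none
Why: Carbonate-mediated methanolysis of the C(sp)–Si bond, to which the silyl ether and the hindered secondary chloride are inert.

**Step 7**
Reactants: 10 tert-butyl{[(3R,5S)-5-chloro-6,6-dimethyloct-7-en-1-yn-3-yl]oxy}dimethylsilane
Product: 11 tert-butyl{[(1R,5S)-5-chloro-4,4-dimethyl-2-vinylcyclohex-2-en-1-yl]oxy}dimethylsilane
Conditions: RuCl2(H2IMes)(PCy3)(=CHPh) (second-generation Grubbs catalyst, 5 mol %), ethylene (1 atm), CH2Cl2 (0.01 M), 40 °C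
Reagents that add atoms: none
Why: The ruthenium methylidene kept alive by ethylene adds to the terminal alkyne with the metal on the internal carbon, the ruthenacyclobutene opens to a vinylcarbene, and this carbene closes onto the neopentyl vinyl group through a ruthenacyclobutane whose cycloreversion releases the 1,3-diene and returns the methylidene. The closest known reaction type is the ethylene-promoted ring-closing enyne metathesis of terminal 1,7-enynes to 1-vinylcyclohexenes. The ring closes in the exo mode as a cyclohexene, with C2=C3 inside the ring and C7=C8 outside it. No stereocentre is created, and C4 and C6 are not touched. The step needs exo closure rather than endo closure to a seven-membered diene, and ring closure rather than oligomerisation; the terminal alkyne and four-atom tether secure the first, while the gem-dimethyl group (which bends the chain and keeps the alkene from homodimerising) and high dilution secure the second, and any 2-substituted butadiene formed by ethylene cross-metathesis at the alkyne should be funnelled to the same product by ring-closing diene metathesis. The propargylic silyl ether and the secondary chloride are inert to the carbene.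

**Step 8**
Reactants: 11 tert-butyl{[(1R,5S)-5-chloro-4,4-dimethyl-2-vinylcyclohex-2-en-1-yl]oxy}dimethylsilane
Product: 12 tert-butyl{[(5R,7S,8aS)-7-chloro-8,8-dimethyl-3,5,6,7,8,8a-hexahydrobenzo[c][1,2]dioxin-5-yl]oxy}dimethylsilane
Conditions: O2, tetraphenylporphyrin (cat.), visible light, CH2Cl2, −20 °C
Reagents that add atoms: dioxygen, O=O
Why: [4+2] cycloaddition of singlet oxygen to the s-cis 1-vinylcyclohexene diene, in which oxygen should bond to C2 and C8 from the face opposite to the C4 silyloxy group and the C6 chlorine (setting C2), the cis-fused 1,2-dioxine fixes C8 cis to C2 on the new C3=C7 bond, and the ene pathway is starved because C1 carries no hydrogen.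

**Step 9**
Reactants: 12 tert-butyl{[(5R,7S,8aS)-7-chloro-8,8-dimethyl-3,5,6,7,8,8a-hexahydrobenzo[c][1,2]dioxin-5-yl]oxy}dimethylsilane
Product: 13 (5R,7S,8aS)-7-chloro-8,8-dimethyl-3,5,6,7,8,8a-hexahydrobenzo[c][1,2]dioxin-5-ol
Conditions: HF·pyridine, THF–pyridine, 0 °C to rt
Reagents that add atoms: none
Why: Fluoride cleavage of the silyl ether under mildly acidic conditions, chosen because basic fluoride would invite Kornblum–DeLaMare opening of the peroxide.

**Step 10**
Reactants: 13 (5R,7S,8aS)-7-chloro-8,8-dimethyl-3,5,6,7,8,8a-hexahydrobenzo[c][1,2]dioxin-5-ol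
Product: 14 (5S,7S,8aR)-5,7-dichloro-8,8-dimethyl-3,5,6,7,8,8a-hexahydrobenzo[c][1,2]dioxine
Conditions: 1-chloro-N,N,2-trimethylprop-1-en-1-amine, CH2Cl2, 0 °C to rt
Reagents that add atoms: 1-chloro-N,N,2-trimethylprop-1-en-1-amine, CC(C)=C(Cl)N(C)C
Why: Deoxychlorination with an α-chloroenamine, in which the alkoxy-iminium chloride ion pair collapses by SN2 with inversion at C4 under neutral, phosphine-free conditions that leave the O–O bond intact.

**Step 11**
Reactants: 14 (5S,7S,8aR)-5,7-dichloro-8,8-dimethyl-3,5,6,7,8,8a-hexahydrobenzo[c][1,2]dioxine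
Product: 15 (1R,3S,5S,6E)-3,5-dichloro-6-(2-hydroxyethylidene)-2,2-dimethylcyclohexan-1-ol (hydroxymethyl group on the same side of the double bond as the ring carbinol)
Conditions: thiourea (1.5 equiv), MeOH–CH2Cl2, 0 °C to rt
Reagents that add atoms: none
Why: Nucleophilic two-electron reduction of the O–O bond by thiourea, the standard passage from 3,6-dihydro-1,2-dioxines to cis-2-ene-1,4-diols, which forms no alkoxy radical and keeps both the C2 configuration and the alkene geometry.

**Step 12**
Reactants: 15 (1R,3S,5S,6E)-3,5-dichloro-6-(2-hydroxyethylidene)-2,2-dimethylcyclohexan-1-ol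
Product: 16 (2S,3Z,4S,6S)-2-bromo-3-(2-bromoethylidene)-4,6-dichloro-1,1-dimethylcyclohexane
Conditions: CBr4 (3 equiv), PPh3 (3 equiv), CH2Cl2, −20 to 0 °C
Reagents that add atoms: tetrabromomethane, BrC(Br)(Br)Br
Why: Twofold Appel bromination, in which the primary allylic oxyphosphonium at C8 is displaced first and the secondary allylic one at C2 by backside attack of bromide, which should invert C2 to the (S)-bromide while the double-bond geometry is untouched.

**Compound list**
1 | prenyl chloride (1-chloro-3-methylbut-2-ene) | CC(C)=CCCl | starting material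
2 | N,N-dimethylformamide | CN(C)C=O | starting material
3 | prenylmagnesium chloride | CC(C)=CC[Mg]Cl | intermediate
4 | 2,2-dimethylbut-3-enal | C=CC(C)(C)C=O | intermediate
5 | 4-(trimethylsilyl)but-3-yn-2-one | CC(=O)C#C[Si](C)(C)C | starting material
6 | (5R)-5-hydroxy-6,6-dimethyl-1-(trimethylsilyl)oct-7-en-1-yn-3-one | C[Si](C)(C)C#CC(=O)C[C@@H](O)C(C)(C)C=C | intermediate
7 | (3R,5R)-6,6-dimethyl-1-(trimethylsilyl)oct-7-en-1-yne-3,5-diol (1,3-anti) | C[Si](C)(C)C#C[C@H](O)C[C@@H](O)C(C)(C)C=C | intermediate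
8 | (3R,5R)-3-[(tert-butyldimethylsilyl)oxy]-6,6-dimethyl-1-(trimethylsilyl)oct-7-en-1-yn-5-ol | C[Si](C)(C)C#C[C@H](O[Si](C)(C)C(C)(C)C)C[C@@H](O)C(C)(C)C=C | intermediate
9 | tert-butyl{[(3R,5S)-5-chloro-6,6-dimethyl-1-(trimethylsilyl)oct-7-en-1-yn-3-yl]oxy}dimethylsilane | C[Si](C)(C)C#C[C@H](O[Si](C)(C)C(C)(C)C)C[C@H](Cl)C(C)(C)C=C | intermediate
10 | tert-butyl{[(3R,5S)-5-chloro-6,6-dimethyloct-7-en-1-yn-3-yl]oxy}dimethylsilane | C#C[C@H](O[Si](C)(C)C(C)(C)C)C[C@H](Cl)C(C)(C)C=C | intermediate
11 | tert-butyl{[(1R,5S)-5-chloro-4,4-dimethyl-2-vinylcyclohex-2-en-1-yl]oxy}dimethylsilane | CC1(C)C=C(C=C)[C@H](O[Si](C)(C)C(C)(C)C)C[C@@H]1Cl | intermediate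
12 | tert-butyl{[(5R,7S,8aS)-7-chloro-8,8-dimethyl-3,5,6,7,8,8a-hexahydrobenzo[c][1,2]dioxin-5-yl]oxy}dimethylsilane (peroxide oxygen at C2 trans to the silyloxy group) | CC1(C)[C@H]2OOCC=C2[C@H](O[Si](C)(C)C(C)(C)C)C[C@@H]1Cl | intermediate
13 | (5R,7S,8aS)-7-chloro-8,8-dimethyl-3,5,6,7,8,8a-hexahydrobenzo[c][1,2]dioxin-5-ol | CC1(C)[C@H]2OOCC=C2[C@H](O)C[C@@H]1Cl | intermediate
14 | (5S,7S,8aR)-5,7-dichloro-8,8-dimethyl-3,5,6,7,8,8a-hexahydrobenzo[c][1,2]dioxine | CC1(C)[C@H]2OOCC=C2[C@@H](Cl)C[C@@H]1Cl | intermediate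
15 | (1R,3S,5S,6E)-3,5-dichloro-6-(2-hydroxyethylidene)-2,2-dimethylcyclohexan-1-ol | CC1(C)[C@@H](O)/C(=C\CO)[C@@H](Cl)C[C@@H]1Cl | intermediate
16 | (2S,3Z,4S,6S)-2-bromo-3-(2-bromoethylidene)-4,6-dichloro-1,1-dimethylcyclohexane (CNP0137413.1) | CC1(C)[C@H](Br)/C(=C\CBr)[C@@H](Cl)C[C@@H]1Cl | target

**Count**
Total steps: 12. Longest linear sequence: 12 steps (1 to 16).

**Steps most likely to fail**

Step 12. The displacement at C2, a secondary allylic carbon flanked by the quaternary C1, may leave the SN2 path. Bromide can enter at C7 with allylic shift, the oxyphosphonium can ionise with loss of the C2 configuration, or the still-free hydroxyl of the half-reacted diol can close onto its activated partner to a 2,5-dihydrofuran. The fallback takes the two displacements apart; it sets out from 15 and returns at 16. Selective silylation of the primary hydroxyl (TBSCl, imidazole, CH2Cl2, −20 °C) should give (1R,3S,5S,6E)-6-{2-[(tert-butyldimethylsilyl)oxy]ethylidene}-3,5-dichloro-2,2-dimethylcyclohexan-1-ol F1, in which no hydroxyl is left to cyclise and the silyloxymethyl group screens C7. The C2 hydroxyl is then converted alone: MsCl and Et3N in THF at −40 °C give the C2 methanesulfonate F2 (not isolated), and LiBr in the same flask displaces it with inversion to (2S,3Z,4S,6S)-2-bromo-3-{2-[(tert-butyldimethylsilyl)oxy]ethylidene}-4,6-dichloro-1,1-dimethylcyclohexane F3. HF·pyridine frees (2Z)-2-[(2S,4S,6S)-2-bromo-4,6-dichloro-3,3-dimethylcyclohexylidene]ethan-1-ol F4, and CBr4/PPh3 at this unhindered primary allylic alcohol gives 16.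

Step 5. The SN2 collapse of the alkoxyphosphonium salt at the neopentyl-type carbinol may be too slow, so that elimination towards C5 or a 1,2-shift from the quaternary carbon takes over on heating. The fallback replaces the one-pot phosphonium activation by a two-stage sulfonate displacement run cold; it sets out from 8 and returns at 9. Tf2O and 2,6-lutidine in CH2Cl2 at −78 °C should give (3R,5R)-3-[(tert-butyldimethylsilyl)oxy]-6,6-dimethyl-1-(trimethylsilyl)oct-7-en-1-yn-5-yl trifluoromethanesulfonate F5, whose far better leaving group is displaced by Bu4NCl in toluene between −40 and 0 °C with inversion to 9.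

Step 10. The peroxide bridge may not survive activation of the neighbouring hydroxyl: the O–O bond can be cleaved, or chloride can enter at C7 with allylic shift. The fallback removes the peroxide before the chlorination; it sets out from 12 and returns at 15. Thiourea in MeOH reduces 12 to (1S,3S,5R,6E)-5-[(tert-butyldimethylsilyl)oxy]-3-chloro-6-(2-hydroxyethylidene)-2,2-dimethylcyclohexan-1-ol F6. 2-Methoxypropene and PPTS tie the two hydroxyls into the seven-membered isopropylidene acetal tert-butyl{[(6R,8S,9aS)-8-chloro-2,2,9,9-tetramethyl-4,6,7,8,9,9a-hexahydro-2H-benzo[d][1,3]dioxepin-6-yl]oxy}dimethylsilane F7. HF·pyridine frees the C4 alcohol (6R,8S,9aS)-8-chloro-2,2,9,9-tetramethyl-4,6,7,8,9,9a-hexahydro-2H-benzo[d][1,3]dioxepin-6-ol F8. PPh3/CCl4, now harmless because no peroxide is present, should invert C4 to (6S,8S,9aR)-6,8-dichloro-2,2,9,9-tetramethyl-4,6,7,8,9,9a-hexahydro-2H-benzo[d][1,3]dioxepine F9, and PPTS in MeOH removes the acetal to give 15.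

**Further compounds**
F1 | step 12 | (1R,3S,5S,6E)-6-{2-[(tert-butyldimethylsilyl)oxy]ethylidene}-3,5-dichloro-2,2-dimethylcyclohexan-1-ol | CC1(C)[C@@H](O)/C(=C\CO[Si](C)(C)C(C)(C)C)[C@@H](Cl)C[C@@H]1Cl
F2 | step 12 | (1R,3S,5S,6E)-6-{2-[(tert-butyldimethylsilyl)oxy]ethylidene}-3,5-dichloro-2,2-dimethylcyclohexyl methanesulfonate | CC1(C)[C@@H](OS(C)(=O)=O)/C(=C\CO[Si](C)(C)C(C)(C)C)[C@@H](Cl)C[C@@H]1Cl
F3 | step 12 | (2S,3Z,4S,6S)-2-bromo-3-{2-[(tert-butyldimethylsilyl)oxy]ethylidene}-4,6-dichloro-1,1-dimethylcyclohexane | CC1(C)[C@H](Br)/C(=C\CO[Si](C)(C)C(C)(C)C)[C@@H](Cl)C[C@@H]1Cl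
F4 | step 12 | (2Z)-2-[(2S,4S,6S)-2-bromo-4,6-dichloro-3,3-dimethylcyclohexylidene]ethan-1-ol | CC1(C)[C@H](Br)/C(=C\CO)[C@@H](Cl)C[C@@H]1Cl
F5 | step 5 | (3R,5R)-3-[(tert-butyldimethylsilyl)oxy]-6,6-dimethyl-1-(trimethylsilyl)oct-7-en-1-yn-5-yl trifluoromethanesulfonate | C[Si](C)(C)C#C[C@H](O[Si](C)(C)C(C)(C)C)C[C@@H](OS(=O)(=O)C(F)(F)F)C(C)(C)C=C
F6 | step 10 | (1S,3S,5R,6E)-5-[(tert-butyldimethylsilyl)oxy]-3-chloro-6-(2-hydroxyethylidene)-2,2-dimethylcyclohexan-1-ol | CC1(C)[C@@H](O)/C(=C\CO)[C@H](O[Si](C)(C)C(C)(C)C)C[C@@H]1Cl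
F7 | step 10 | tert-butyl{[(6R,8S,9aS)-8-chloro-2,2,9,9-tetramethyl-4,6,7,8,9,9a-hexahydro-2H-benzo[d][1,3]dioxepin-6-yl]oxy}dimethylsilane | CC1(C)[C@H]2OC(C)(C)OCC=C2[C@H](O[Si](C)(C)C(C)(C)C)C[C@@H]1Cl
F8 | step 10 | (6R,8S,9aS)-8-chloro-2,2,9,9-tetramethyl-4,6,7,8,9,9a-hexahydro-2H-benzo[d][1,3]dioxepin-6-ol | CC1(C)[C@H]2OC(C)(C)OCC=C2[C@H](O)C[C@@H]1Cl
F9 | step 10 | (6S,8S,9aR)-6,8-dichloro-2,2,9,9-tetramethyl-4,6,7,8,9,9a-hexahydro-2H-benzo[d][1,3]dioxepine | CC1(C)[C@H]2OC(C)(C)OCC=C2[C@@H](Cl)C[C@@H]1Cl
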